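**Plan**

- Retrosynthesis: the two C–C bonds of the 4-hydroxy-3-methylfuran-2(5H)-one ring that flank its enolic C3=C4 unit (C2–C3 and C4–C5) are cut together. This leaves methylketene and the (Z)-enol ethyl carbonate of a C21 aldehyde. Next cuts: C15–C16 (allylic bromide + alkyl Grignard reagent), then C5–C6 (furylmethyl Grignard reagent + geranyl chloride).
- Enabling feature: in the furanone ring, O1 is bonded to the lactone carbonyl carbon C2 and to the sp2 carbon C5 that carries the exocyclic alkene. O1–C2(=O) is thus a carbonate in disguise on an aldehyde enol. Its carbonyl can direct metalation of C5 (polarity reversal of the aldehyde carbon) and then acylate the enolate that forms when this carbanion adds to the ketene.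
- Forward: furylmethyl + geranyl chloride give dendrolasin; terminal allylic oxidation and bromination follow; the chiral C16–C21 Grignard reagent is joined; acetal → aldehyde → (Z)-enol carbonate. The tetronic acid, the only ring made in the route, is closed last and needs no protecting group.
- Stereochemistry: C18 (S) comes from the chiral pool, (R)-methyl hydrogen 3-methylglutarate, whose two arms are differentiated chemoselectively. The 7E and 12E alkenes come from geranyl chloride and an (E)-selective allylic oxidation. The (Z)-ylidene geometry is set at the enol carbonate and carried through a configurationally stable α-oxyvinyl metal.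

Key step: step 13

Assumption: furan-3-ylmethanol, geranyl chloride, (R)-methyl hydrogen 3-methylglutarate and 2-bromopropanoyl bromide are taken as the commercial starting materials; methylketene is made fresh from the last of these and used as a cold THF solution.

**Route**

Step 1
Reactants: 1 furan-3-ylmethanol
Product: 3 3-(chloromethyl)furan, via furan-3-ylmethyl methanesulfonate 2 (not isolated)
Conditions: MsCl, LiCl, 2,4,6-collidine, DMF, 0 °C
Reagents that add atoms: lithium chloride, [Li+].[Cl-]
Why: The primary furylmethyl alcohol is mesylated and the mesylate is displaced in situ by chloride (SN2) under buffered, non-acidic conditions that spare the acid-sensitive furan.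

Step 2
Reactants: 3 3-(chloromethyl)furan; 4 geranyl chloride
Product: 6 dendrolasin, via (furan-3-ylmethyl)magnesium chloride 5 (not isolated)
Conditions: Mg, THF, 0 °C to rt; then 4, Li2CuCl4 (cat.), THF, 0 °C
Reagents that add atoms: none
Why: Li2CuCl4-catalysed Grignard cross-coupling should join the furylmethyl carbon to the primary allylic carbon of geranyl chloride with SN2 regiochemistry and retention of the (E)-alkene.

Step 3
Reactants: 6 dendrolasin
Product: 7 (2E,6E)-9-(furan-3-yl)-2,6-dimethylnona-2,6-dien-1-ol
Conditions: SeO2 (cat.), t-BuOOH, salicylic acid (cat.), CH2Cl2, 0 °C to rt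
Reagents that add atoms: tert-butyl hydroperoxide, CC(C)(C)OO
Why: Riley allylic oxidation (ene reaction then [2,3]-sigmatropic shift) should attack the terminal isopropylidene group at its (E)-methyl, as in the ω-hydroxylation of geranyl and farnesyl derivatives, giving the (E)-allylic alcohol.

Step 4
Reactants: 7 (2E,6E)-9-(furan-3-yl)-2,6-dimethylnona-2,6-dien-1-ol
Product: 8 3-[(3E,7E)-9-bromo-4,8-dimethylnona-3,7-dien-1-yl]furan
Conditions: CBr4, PPh3, CH2Cl2, 0 °C
Reagents that add atoms: carbon tetrabromide, BrC(Br)(Br)Br
Why: The Appel reaction converts the primary allylic alcohol into the bromide under neutral conditions without allylic transposition or loss of alkene geometry.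

Step 5
Reactants: 9 (R)-methyl hydrogen 3-methylglutarate
Product: 11 (S)-4-methyltetrahydro-2H-pyran-2-one, via (S)-5-hydroxy-3-methylpentanoic acid 10 (not isolated)
Conditions: LiBH4, THF, 0 °C to reflux; then 2 M HCl, rt
Reagents that add atoms: none
Why: Chemoselective borohydride reduction takes the methyl ester while the lithium carboxylate is inert, and acid then closes the δ-lactone; the two arms of the glutarate are thereby told apart and the stereocentre (later C18, S) is carried over from the chiral pool untouched.

Step 6
Reactants: 11 (S)-4-methyltetrahydro-2H-pyran-2-one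
Product: 13 methyl (R)-5-bromo-3-methylpentanoate, via (R)-5-bromo-3-methylpentanoic acid 12 (not isolated)
Conditions: HBr (gas), MeOH, 0 °C to rt
Reagents that add atoms: hydrogen bromide, Br; methanol, CO
Why: Bromide opens the protonated lactone at the O–CH2 carbon (SN2) and the acid is esterified in situ (Fischer esterification), the classical conversion of a lactone into an ω-bromo ester; the descriptor changes to R only because bromine raises the priority of that arm.

Step 7
Reactants: 13 methyl (R)-5-bromo-3-methylpentanoate
Product: 15 (R)-5-bromo-3-methylpentanal, via aluminium hemiacetal 14 (not isolated)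
Conditions: i-Bu2AlH, CH2Cl2, −78 °C; aqueous potassium sodium tartrate work-up
Reagents that add atoms: none
Why: Partial ester reduction stops at the tetrahedral aluminium hemiacetal at −78 °C, which releases the aldehyde only on work-up, and the remote primary bromide is not touched.

Step 8
Reactants: 15 (R)-5-bromo-3-methylpentanal
Product: 16 (R)-5-bromo-1,1-dimethoxy-3-methylpentane
Conditions: HC(OMe)3, p-TsOH (cat.), CH2Cl2, rt
Reagents that add atoms: trimethyl orthoformate, COC(OC)OC
Why: Acid-catalysed acetalisation with the orthoformate as methoxy source and water scavenger masks the aldehyde for the Grignard step.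

Step 9
Reactants: 16 (R)-5-bromo-1,1-dimethoxy-3-methylpentane; 8 3-[(3E,7E)-9-bromo-4,8-dimethylnona-3,7-dien-1-yl]furan
Product: 18 3-[(3E,7E,12S)-14,14-dimethoxy-4,8,12-trimethyltetradeca-3,7-dien-1-yl]furan, via Grignard reagent 17 (not isolated)
Conditions: Mg, THF, 40 °C; then 8, Li2CuCl4 (cat.), THF, −20 to 0 °C
Reagents that add atoms: none
Why: The acetal-bearing primary alkyl Grignard reagent should couple with the primary allylic bromide under Li2CuCl4 catalysis at the α-carbon (SN2, not SN2′), joining C16 to C15 with the (E)-alkene intact.

Step 10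
Reactants: 18 3-[(3E,7E,12S)-14,14-dimethoxy-4,8,12-trimethyltetradeca-3,7-dien-1-yl]furan
Product: 19 (3S,7E,11E)-14-(furan-3-yl)-3,7,11-trimethyltetradeca-7,11-dienal
Conditions: oxalic acid, THF–H2O, rt
Reagents that add atoms: water, O
Why: Mild acid-catalysed acetal hydrolysis should free the aldehyde without harming the furan or the trisubstituted alkenes, and the stereocentre, being β to the carbonyl, cannot epimerise.

Step 11
Reactants: 19 (3S,7E,11E)-14-(furan-3-yl)-3,7,11-trimethyltetradeca-7,11-dienal
Product: 21 ethyl (1Z,3S,7E,11E)-14-(furan-3-yl)-3,7,11-trimethyltetradeca-1,7,11-trien-1-yl carbonate, via potassium (Z)-enolate 20 (not isolated)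
Conditions: KN(SiMe3)2, THF, −78 °C; then ClCO2Et, −78 to 0 °C
Reagents that add atoms: ethyl chloroformate, CCOC(=O)Cl
Why: Kinetic enolisation with the hindered potassium amide should outrun aldol addition, and O-acylation of the potassium enolate by the hard chloroformate gives the enol carbonate; aldehyde enolates are expected mainly in the (Z) geometry (chain cis to oxygen), and any (E) isomer is removed by chromatography.

Step 12
Reactants: 22 2-bromopropanoyl bromide
Product: 23 methylketene
Conditions: Zn dust, THF, −10 °C, reduced pressure, co-distilled with THF into a −78 °C receiver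
Reagents that add atoms: none
Why: Zinc-mediated 1,2-dehalogenation of an α-bromoacyl bromide is the standard ketene synthesis, and sweeping the monomer out with THF keeps it from dimerising.

Step 13
Reactants: 21 ethyl (1Z,3S,7E,11E)-14-(furan-3-yl)-3,7,11-trimethyltetradeca-1,7,11-trien-1-yl carbonate; 23 methylketene
Product: 27 variabilin, via α-magnesio enol carbonate 24 (not isolated), via chloromagnesium ketone enolate 25 (not isolated), via chloromagnesium tetronate 26 (not isolated)
Conditions: TMPMgCl·LiCl [(2,2,6,6-tetramethylpiperidin-1-yl)magnesium chloride–lithium chloride, 1.1 equiv], THF, −30 °C; then 23 in THF, −78 °C to rt; 1 M HCl work-up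
Reagents that add atoms: none
Why: Proposed new method: the carbonate carbonyl holds the amide base next to the geminal enol C–H, so deprotonation gives an α-magnesio enol carbonate (an acyl-anion equivalent of the aldehyde carbon); this adds to the carbonyl carbon of methylketene (ring bond C4–C5) to give a ketone enolate, whose α-carbon attacks the carbonate carbonyl (ring bond C2–C3) with loss of ethoxide, and the resulting tetronate is protonated on work-up. The closest known reaction types are the α-lithiation and electrophile trapping of 1-alkenyl carbamates, the directed magnesiation of aryl carbonates, the addition of organolithium and Grignard reagents to ketenes, and the Dieckmann ring closure used for tetronic acids. The furanone ring closes by a 5-(enolendo)-exo-trig acyl substitution, the same mode as that Dieckmann closure; if the tetrahedral intermediate instead opens to the β-keto ester, the freed enolate oxygen should relactonise onto the ethyl ester, so both paths lead to the stabilised tetronate. No new stereocentre is formed: the (Z) geometry of the exocyclic alkene is inherited from 21 because α-oxyvinyl metals keep their configuration, and C18 is not acidic under these conditions. The step needs metalation at the enol C–H and not at furan C2–H (secured by chelation to the carbonate carbonyl, low temperature and one equivalent of base), no 1,2-shift of the ethoxycarbonyl group (secured by the covalent C–Mg bond), and C- over O-acylation of the enolate (secured because only C-acylation ends in the tetronate anion).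

**Compound list**

1 | furan-3-ylmethanol | OCc1ccoc1 | starting material
2 | furan-3-ylmethyl methanesulfonate | CS(=O)(=O)OCc1ccoc1 | intermediate
3 | 3-(chloromethyl)furan | ClCc1ccoc1 | intermediate
4 | geranyl chloride, (2E)-1-chloro-3,7-dimethylocta-2,6-diene | CC(C)=CCC/C(C)=C/CCl | starting material
5 | (furan-3-ylmethyl)magnesium chloride | Cl[Mg]Cc1ccoc1 | intermediate
6 | dendrolasin, 3-[(3E)-4,8-dimethylnona-3,7-dien-1-yl]furan | CC(C)=CCC/C(C)=C/CCc1ccoc1 | intermediate
7 | (2E,6E)-9-(furan-3-yl)-2,6-dimethylnona-2,6-dien-1-ol | OC/C(C)=C/CC/C(C)=C/CCc1ccoc1 | intermediate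
8 | 3-[(3E,7E)-9-bromo-4,8-dimethylnona-3,7-dien-1-yl]furan | BrC/C(C)=C/CC/C(C)=C/CCc1ccoc1 | intermediate
9 | (R)-methyl hydrogen 3-methylglutarate, (3R)-5-methoxy-3-methyl-5-oxopentanoic acid | COC(=O)C[C@H](C)CC(=O)O | starting material
10 | (S)-5-hydroxy-3-methylpentanoic acid | OCC[C@H](C)CC(=O)O | intermediate
11 | (S)-4-methyltetrahydro-2H-pyran-2-one | O=C1C[C@@H](C)CCO1 | intermediate
12 | (R)-5-bromo-3-methylpentanoic acid | OC(=O)C[C@@H](C)CCBr | intermediate
13 | methyl (R)-5-bromo-3-methylpentanoate | COC(=O)C[C@@H](C)CCBr | intermediate
14 | aluminium hemiacetal, [(3R)-5-bromo-1-methoxy-3-methylpentoxy]bis(2-methylpropyl)alumane | COC(O[Al](CC(C)C)CC(C)C)C[C@@H](C)CCBr | intermediate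
15 | (R)-5-bromo-3-methylpentanal | O=CC[C@@H](C)CCBr | intermediate
16 | (R)-5-bromo-1,1-dimethoxy-3-methylpentane | COC(OC)C[C@@H](C)CCBr | intermediate
17 | [(3R)-5,5-dimethoxy-3-methylpentyl]magnesium bromide | COC(OC)C[C@@H](C)CC[Mg]Br | intermediate
18 | 3-[(3E,7E,12S)-14,14-dimethoxy-4,8,12-trimethyltetradeca-3,7-dien-1-yl]furan | COC(OC)C[C@@H](C)CCC/C(C)=C/CC/C(C)=C/CCc1ccoc1 | intermediate
19 | (3S,7E,11E)-14-(furan-3-yl)-3,7,11-trimethyltetradeca-7,11-dienal | O=CC[C@@H](C)CCC/C(C)=C/CC/C(C)=C/CCc1ccoc1 | intermediate
20 | potassium (1Z,3S,7E,11E)-14-(furan-3-yl)-3,7,11-trimethyltetradeca-1,7,11-trien-1-olate | [K+].[O-]/C=C\[C@@H](C)CCC/C(C)=C/CC/C(C)=C/CCc1ccoc1 | intermediate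
21 | ethyl (1Z,3S,7E,11E)-14-(furan-3-yl)-3,7,11-trimethyltetradeca-1,7,11-trien-1-yl carbonate | CCOC(=O)O/C=C\[C@@H](C)CCC/C(C)=C/CC/C(C)=C/CCc1ccoc1 | intermediate
22 | 2-bromopropanoyl bromide | CC(Br)C(=O)Br | starting material
23 | methylketene, prop-1-en-1-one | CC=C=O | intermediate
24 | α-magnesio enol carbonate, chloromagnesium derivative of 21 metalated at C1 of the enol (chain still cis to the carbonate oxygen) | CCOC(=O)O/C([Mg]Cl)=C\[C@@H](C)CCC/C(C)=C/CC/C(C)=C/CCc1ccoc1 | intermediate
25 | chloromagnesium enolate of the 3-oxo-4-(ethoxycarbonyloxy) enone formed from 24 and methylketene | CCOC(=O)O/C(=C\[C@@H](C)CCC/C(C)=C/CC/C(C)=C/CCc1ccoc1)C(O[Mg]Cl)=CC | intermediate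
26 | chloromagnesium tetronate of variabilin | CC1=C(O[Mg]Cl)/C(=C/[C@@H](C)CCC/C(C)=C/CC/C(C)=C/CCc2ccoc2)OC1=O | intermediate
27 | variabilin, (5Z)-5-[(2S,6E,10E)-13-(furan-3-yl)-2,6,10-trimethyltrideca-6,10-dien-1-ylidene]-4-hydroxy-3-methylfuran-2(5H)-one | CC1=C(O)/C(=C/[C@@H](C)CCC/C(C)=C/CC/C(C)=C/CCc2ccoc2)OC1=O | target

**Step count and risks**

Total step count: 13. Longest linear sequence: 8 steps (steps 1–4, then 9, 10, 11 and 13; the branch through steps 5–8 is equally long, and step 12 is a one-step side branch).

Steps most likely to fail:

Step 13 (proposed new method). The amide base may instead metalate the furan at C2, the metalated carbonate may undergo 1,2-shift of its ethoxycarbonyl group before the ketene arrives, or the enolate may be acylated on oxygen while the ketene oligomerises. The fallback uses known reaction types, sets out from aldehyde 19 and returns at 27. The aldehyde is enolised as in step 11 and trapped with N,N-diisopropylcarbamoyl chloride to give the (Z)-enol N,N-diisopropylcarbamate F1. This is α-lithiated with n-BuLi and TMEDA at −78 °C and acylated with N-methoxy-N-methylpropanamide to give the α-carbamoyloxy enone F2. LiN(SiMe3)2 then brings about an anionic O-to-C carbamoyl transfer of the Baker–Venkataraman type to the diketo amide F3, which is lactonised with loss of diisopropylamine by warming in acetic acid to give 27. The acid-mediated closure is the weak point of this fallback for so acid-sensitive a polyene.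

Step 11. Enolisation may give poor (Z)/(E) control, or aldol self-condensation may compete with deprotonation. The fallback sets out from 19 and returns at 21. Thermodynamic silylation (Me3SiCl, NaI, Et3N, MeCN) gives the (Z)-trimethylsilyl enol ether F4, which can be purified and checked for geometry. Cleavage with MeLi releases the lithium (Z)-enolate with retention of geometry, and ethyl chloroformate acylates it on oxygen to give 21.

Step 3. The oxidant may degrade the furan ring, or oxidation may occur at the allylic positions of the internal alkene. The fallback sets out from geranyl chloride 4 and returns at 7, with the oxidation done before the furan is present. SeO2 and t-BuOOH convert 4 into (2E,6E)-8-chloro-2,6-dimethylocta-2,6-dien-1-ol F5. This is coupled with two equivalents of Grignard reagent 5 under Li2CuCl4 catalysis (the first equivalent forms the magnesium alkoxide) to give alcohol 7.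

**Further compounds**

F1 | step 13 | (1Z,3S,7E,11E)-14-(furan-3-yl)-3,7,11-trimethyltetradeca-1,7,11-trien-1-yl N,N-di(propan-2-yl)carbamate | CC(C)N(C(C)C)C(=O)O/C=C\[C@@H](C)CCC/C(C)=C/CC/C(C)=C/CCc1ccoc1
F2 | step 13 | (4Z,6S,10E,14E)-17-(furan-3-yl)-6,10,14-trimethyl-3-oxoheptadeca-4,10,14-trien-4-yl N,N-di(propan-2-yl)carbamate | CCC(=O)/C(OC(=O)N(C(C)C)C(C)C)=C/[C@@H](C)CCC/C(C)=C/CC/C(C)=C/CCc1ccoc1
F3 | step 13 | (6S,10E,14E)-17-(furan-3-yl)-2,6,10,14-tetramethyl-3,4-dioxo-N,N-di(propan-2-yl)heptadeca-10,14-dienamide | CC(C(=O)N(C(C)C)C(C)C)C(=O)C(=O)C[C@@H](C)CCC/C(C)=C/CC/C(C)=C/CCc1ccoc1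
F4 | step 11 | trimethyl{[(1Z,3S,7E,11E)-14-(furan-3-yl)-3,7,11-trimethyltetradeca-1,7,11-trien-1-yl]oxy}silane | C[Si](C)(C)O/C=C\[C@@H](C)CCC/C(C)=C/CC/C(C)=C/CCc1ccoc1
F5 | step 3 | (2E,6E)-8-chloro-2,6-dimethylocta-2,6-dien-1-ol | OC/C(C)=C/CC/C(C)=C/CCl
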